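The target in these flasks is starting material that has spent time with the enzyme, so I reckon each yield from two times: how long the starting material stays in the flask, and how long the enzyme takes to convert it.

| flask | starting material | second substrate | enzyme | remark | time |
|---|---|---|---|---|---|
| Friday's | 0.20 M | 0.20 M | 20 µM | run made earlier |  |
| Wednesday's | 0.20 M | 0.20 M | 10 µM | run made earlier |  |
| Sunday's | 0.20 M | 0.20 M | 15 µM | run made earlier |  |
| Thursday's | 0.20 M | 0.10 M | 20 µM | run made earlier |  |
| alder | 0.20 M (in portions, 2, over 8.0 min) | 0.200 M | 20 µM | first portion at the start, last at 8.0 min | 10 min |
| cedar | 0.20 M (fed, over 8.0 min) | 0.200 M | 20 µM | all else is in the flask from the start; the feed brings no volume worth counting | 10 min |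
| birch | 0.20 M | 0.200 M | 20 µM | everything together at the start | 10 min |
| oak | 0.20 M | 0.200 M (fed, over 8.0 min) | 20 µM | all else is in the flask from the start; the feed brings no volume worth counting | 10 min |
| elm | 0.20 M (fed, over 2.0 min) | 0.200 M | 20 µM | all else is in the flask from the start; the feed brings no volume worth counting | 10 min |

- Friday's (time / min: target / %, starting material / %): 1.33: 8.4, 92.7; 4.00: 18.8, 78.6; 6.00: 29.2, 71.8; 10.0: 42.6, 58.4
- Wednesday's (time / min: target / %, starting material / %): 0.667: 1.9, 97.1; 1.33: 3.6, 95.9; 3.00: 7.2, 93.7; 8.00: 17.0, 81.1
- Sunday's (time / min: target / %, starting material / %): 2.00: 7.1, 91.7; 4.00: 16.2, 84.4; 6.00: 22.7, 77.9; 8.00: 26.9, 72.0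
- Thursday's (time / min: target / %, starting material / %): 1.00: 4.5, 93.9; 3.00: 18.3, 83.2; 5.00: 25.4, 73.5; 8.00: 40.8, 61.9

(scatter of a reading: 1 percentage point)

- steps that have been proposed: starting material + enzyme <-> complex A; complex A -> enzyme + target; second substrate + enzyme <-> complex B; complex B -> enzyme + second product; enzyme <-> dormant form

- which flask leads in amount of target, in percent of the starting material charged ("all alike" within 1.5 percentage points) (alder / cedar / birch / oak / elm / all alike)
- how much target is there at the end, in percent of the starting material charged: alder
- how much target is there at the end, in percent of the starting material charged: cedar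
- how much target is there at the end, in percent of the starting material charged: birch
- how much target is there at the end, in percent of the starting material charged: oak
- how much target is there at the end, in percent of the starting material charged: elm

I read the second time from Friday's run, which has birch's charges. Averaging its two measures of what remains unconverted at 10.0 min gives a pseudo-first-order constant of 0.0546 min⁻¹, a reading, so the conversion time is 18.3 min. Birch's starting material stays 10 min, which is 0.546 conversion times. I call this ratio the exposure, the mean stay of the starting material divided by the conversion time, and I take the yield as one minus e to the minus exposure: 42.1% for birch.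

For a feed I replace the curve by its mean. Cedar's steady feed and alder's two portions both give a mean stay of 6.00 min, so their exposure is 0.328 and their yield 28.0%. Elm's mean stay of 9.00 min gives 0.492 and 38.8%. Reckoned portion by portion, alder comes to 26.2%, so the mean moves my figure by under 2 points there, less than the distance to birch.

Oak keeps the full stay but gains speed. Thursday's run, read the same way but at 8.00 min, gives 0.0627 min⁻¹, also a reading, which is 1.15 times Friday's constant. By my reckoning, oak's steady feed gives a mean [second substrate] of half the charge over 8.0 min, which is the level Thursday's run started from, so I count that time at Thursday's constant. This adds 0.0645 to birch's exposure and makes 0.611, the highest, with 45.7% of target. That is 3.6 percentage points ahead of birch, against a margin of 1.5 points.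

The forecast gives alder 28%, cedar 29%, birch 42.5%, oak 46% and elm 39.5%, with oak first: “Oak should lead, though its margin over birch is small.”

The flasks end at 27.8% for alder, 27.6% for cedar, 42.3% for birch, 44.5% for oak and 38.7% for elm, so oak leads birch by 2.2 points.

    starting material + enzyme ⇌ complex A (K = 4.20 M⁻¹, k = 19000 M⁻¹ s⁻¹)
    complex A → enzyme + target (k = 26.0 s⁻¹)
    second substrate + enzyme ⇌ complex B (K = 2.00 M⁻¹, k = 12000 M⁻¹ s⁻¹)
    complex B → enzyme + second product (k = 13.0 s⁻¹)
    enzyme ⇌ dormant form (K = 0.560, k = 0.00230 s⁻¹)

A flask like oak but with 0.80 M of second substrate ends at 36.5%, less than birch. For oak read at 15 min, I stretch birch's exposure in proportion and add oak's bonus, which makes 0.884 and gives 58.7% of target, and that flask holds 58.3% of target.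

All runs come from a simulation from invented constants; noise was put on by code.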